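**Plan**
1. Retrosynthesis: remove the three esters and the 8,9-epoxide, trace O-6/H-5 back to a C5=C6 alkene and O-10 back to boron. The resulting dauca-5,8-diene is cut at C1–C10 by a retro divinylcyclopropane rearrangement (C6–C8 re-joined as a cyclopropane, C7 its CH2). Then C4–isopropyl (carbonyl addition), C9=C10 (olefination) and C5–C6 (Negishi coupling) are cut, giving an iodocyclopropane and an iodocyclopentenone.
2. Forward: the cyclopentenone (five-membered ring, bought) and the cyclopropane are made separately and joined at C5–C6. The seven-membered ring is then closed onto the five-membered ring by the [3,3] shift that forms C1–C10 and opens the temporary three-membered ring.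
3. Enabling feature: in the seven-membered ring (C1, C5, C6, C7, C8, C9, C10) the pairs C5/C6 (H, O-acyl) and C8/C9 (epoxide) are alkene-level and flank the lone methylene C7, with the C1–C10 bond opposite it. This is the pattern of a cyclohepta-1,4-diene born from a cis-divinylcyclopropane.
4. Stereochemistry: C6/C8 of the cyclopropane are set by a Charette cyclopropanation and transferred through the boat transition state to C1 and C10. The bought C2 silyloxy centre steers C4 and keeps the reacting face clear. O-10 then directs the epoxide (C8, C9) and, through a silicon tether, H-5 and O-6. The C4 hydroxyl finally directs the reduction that corrects C2.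

Key step: step 10

Remark on numbering: bicyclic compounds are named on the daucane skeleton (bicyclo[5.3.0]decane). C1 is the ring-fusion carbon bearing Me-15; C2, C3, C4 (bearing the isopropyl group) and C5 (second ring-fusion carbon) complete the five-membered ring; C6–C10 complete the seven-membered ring; C8 bears Me-14. β is the face of Me-15. Monocyclic precursors are described with the same atom labels.
Assumption: the (4R,5R)-dioxaborolane ligand is taken to deliver CH2 to the alkene face that gives (1R,2R)-4, as it does for other allylic alcohols; if not, the enantiomeric ligand is used.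

**Route**

Step 1
Reactants: 1 prop-2-yn-1-ol
Product: 3 (2Z)-3-iodo-2-methylprop-2-en-1-ol, via alkenylmagnesium alkoxide 2 (not isolated)
Conditions: MeMgBr (2.5 equiv), CuI (10 mol %), THF, −10 °C to rt; then I2, −10 °C
Reagents that add atoms: methylmagnesium bromide (C[Mg]Br); iodine (II)
Why: Copper-catalysed anti-carbomagnesiation of the propargylic alkoxide places magnesium cis to the CH2O group in a five-membered chelate, so iodinolysis with retention should give the Z iodide whose geometry later fixes the cis cyclopropane.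

Step 2
Reactants: 3 (2Z)-3-iodo-2-methylprop-2-en-1-ol
Product: 4 [(1R,2R)-2-iodo-1-methylcyclopropyl]methanol
Conditions: Zn(CH2I)2·DME (from Et2Zn, CH2I2, DME), (4R,5R)-2-butyl-N,N,N',N'-tetramethyl-1,3,2-dioxaborolane-4,5-dicarboxamide (1.2 equiv), CH2Cl2, −10 °C to rt; aqueous NaOH work-up
Reagents that add atoms: diiodomethane (ICI)
Why: Charette asymmetric Simmons–Smith cyclopropanation, in which the zinc alkoxide bound to the chiral dioxaborolane delivers CH2 to one alkene face stereospecifically (I and CH2OH stay cis), sets C6 and C8.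

Step 3
Reactants: 5 (4R)-4-[(tert-butyldimethylsilyl)oxy]cyclopent-2-en-1-one
Product: 6 tert-butyldimethyl{[(1R,2R)-2-methyl-4-[(trimethylsilyl)oxy]cyclopent-3-en-1-yl]oxy}silane
Conditions: MeMgBr, CuBr·SMe2 (10 mol %), TMSCl, DMPU, THF, −78 °C
Reagents that add atoms: methylmagnesium bromide (C[Mg]Br); chlorotrimethylsilane (C[Si](C)(C)Cl)
Why: Copper-catalysed conjugate addition anti to the silyloxy group with in situ silyl trapping gives the enol ether regiospecifically, bringing in the carbon that becomes Me-15.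

Step 4
Reactants: 6 tert-butyldimethyl{[(1R,2R)-2-methyl-4-[(trimethylsilyl)oxy]cyclopent-3-en-1-yl]oxy}silane
Product: 7 (4R)-4-[(tert-butyldimethylsilyl)oxy]-3-methylcyclopent-2-en-1-one
Conditions: Pd(OAc)2 (1.05 equiv), MeCN, rt
Reagents that add atoms: none
Why: Saegusa–Ito oxidation, in which the palladium enolate undergoes β-hydride elimination toward the methyl-bearing carbon, regenerates the enone with the new β-methyl group and leaves the silyloxy centre untouched.

Step 5
Reactants: 7 (4R)-4-[(tert-butyldimethylsilyl)oxy]-3-methylcyclopent-2-en-1-one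
Product: 8 (4R)-4-[(tert-butyldimethylsilyl)oxy]-2-iodo-3-methylcyclopent-2-en-1-one
Conditions: I2, pyridine, DMAP (cat.), CH2Cl2, rt
Reagents that add atoms: iodine (II)
Why: α-Iodination of the enone by reversible conjugate addition of the amine, iodination of the enolate and elimination puts iodine on the carbon that becomes C5.

Step 6
Reactants: 4 [(1R,2R)-2-iodo-1-methylcyclopropyl]methanol; 8 (4R)-4-[(tert-butyldimethylsilyl)oxy]-2-iodo-3-methylcyclopent-2-en-1-one
Product: 11 (4R)-4-[(tert-butyldimethylsilyl)oxy]-2-[(1R,2S)-2-(hydroxymethyl)-2-methylcyclopropyl]-3-methylcyclopent-2-en-1-one, via cyclopropyllithium alkoxide 9 (not isolated), via cyclopropylzinc chloride 10 (not isolated)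
Conditions: 4, t-BuLi (3.1 equiv), Et2O, −78 °C; ZnCl2, THF, −78 to 0 °C; then 8, Pd(OAc)2 (5 mol %), SPhos (10 mol %), THF, rt to 40 °C
Reagents that add atoms: none
Why: Iodine–lithium exchange on the cyclopropyl iodide and transmetalation to zinc proceed with retention, and Negishi coupling with the α-iodoenone forms the C5–C6 bond while the alkoxide and silyl ether are tolerated.

Step 7
Reactants: 11 (4R)-4-[(tert-butyldimethylsilyl)oxy]-2-[(1R,2S)-2-(hydroxymethyl)-2-methylcyclopropyl]-3-methylcyclopent-2-en-1-one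
Product: 12 (1S,2R)-2-[(3R)-3-[(tert-butyldimethylsilyl)oxy]-2-methyl-5-oxocyclopent-1-en-1-yl]-1-methylcyclopropane-1-carbaldehyde
Conditions: Dess–Martin periodinane, NaHCO3, CH2Cl2, 0 °C to rt; used at once
Reagents that add atoms: none
Why: Dess–Martin oxidation of the only free alcohol gives the aldehyde under neutral conditions, and immediate use avoids reversible retro-Claisen isomerisation of the cis-2-vinylcyclopropanecarbaldehyde.

Step 8
Reactants: 12 (1S,2R)-2-[(3R)-3-[(tert-butyldimethylsilyl)oxy]-2-methyl-5-oxocyclopent-1-en-1-yl]-1-methylcyclopropane-1-carbaldehyde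
Product: 13 (4R)-4-[(tert-butyldimethylsilyl)oxy]-3-methyl-2-{(1R,2R)-2-methyl-2-[(E)-2-(4,4,5,5-tetramethyl-1,3,2-dioxaborolan-2-yl)ethenyl]cyclopropyl}cyclopent-2-en-1-one
Conditions: CrCl2 (8 equiv), Cl2CHBpin (2 equiv), LiI (4 equiv), THF, rt
Reagents that add atoms: 2-(dichloromethyl)-4,4,5,5-tetramethyl-1,3,2-dioxaborolane (ClC(Cl)B1OC(C)(C)C(C)(C)O1)
Why: Takai–Utimoto olefination, in which the geminal dichromium species adds to the aldehyde chemoselectively (ketone inert) and eliminates to the E alkenylboronate, installs C10 as a latent alcohol with the geometry that later defines its configuration.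

Step 9
Reactants: 13 (4R)-4-[(tert-butyldimethylsilyl)oxy]-3-methyl-2-{(1R,2R)-2-methyl-2-[(E)-2-(4,4,5,5-tetramethyl-1,3,2-dioxaborolan-2-yl)ethenyl]cyclopropyl}cyclopent-2-en-1-one
Product: 14 (1R,4R)-4-[(tert-butyldimethylsilyl)oxy]-3-methyl-2-{(1R,2R)-2-methyl-2-[(E)-2-(4,4,5,5-tetramethyl-1,3,2-dioxaborolan-2-yl)ethenyl]cyclopropyl}-1-(propan-2-yl)cyclopent-2-en-1-ol
Conditions: i-PrMgCl (3 equiv), anhydrous CeCl3 (3 equiv), THF, −78 °C
Reagents that add atoms: isopropylmagnesium chloride (CC(C)[Mg]Cl)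
Why: Organocerium (Imamoto) 1,2-addition to the cyclopentenone carbonyl at −78 °C, where the pinacol boronate should not be attacked, occurs anti to the C2 silyloxy group across the ring, so isopropyl enters α and the C4 hydroxyl is β.

Step 10
Reactants: 14 (1R,4R)-4-[(tert-butyldimethylsilyl)oxy]-3-methyl-2-{(1R,2R)-2-methyl-2-[(E)-2-(4,4,5,5-tetramethyl-1,3,2-dioxaborolan-2-yl)ethenyl]cyclopropyl}-1-(propan-2-yl)cyclopent-2-en-1-ol
Product: 15 2β-[(tert-butyldimethylsilyl)oxy]-10α-(4,4,5,5-tetramethyl-1,3,2-dioxaborolan-2-yl)dauca-5,8-dien-4β-ol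
Conditions: degassed o-xylene, BHT (cat.), base-washed sealed tube, 150 °C
Reagents that add atoms: none
Why: Heating brings the cis-disposed cyclopentenyl and (E)-borylvinyl groups over the cyclopropane, and a concerted [3,3] shift through the boat transition state breaks the C6–C8 cyclopropane bond while C1–C10 forms, the released ring strain making it irreversible. The closest known reaction type is the cis-divinylcyclopropane–cycloheptadiene rearrangement of 1-(2-vinylcyclopropyl)cycloalkenes, which gives hydroazulenes with an angular methyl group. The seven-membered ring closes in a sigmatropic ring-expansion mode (both alkenes endo over the three-membered ring), leaving C5=C6 and C8=C9 exactly where oxygen is needed later. The quaternary C1 is fixed by the cyclopropane configuration (C6, C8 from step 2), which lets C10 reach only the α face of the C1=C5 alkene, and C10 is fixed by the E geometry of the alkenylboronate, whose boron sits outward in the boat and ends up trans to Me-15. The step needs the cis cyclopropane (secured by the Z alkene of step 1), the endo rotamer about C5–C6 (the small H-6 eclipses C4) and an unhindered reacting face, which is why the C2 silyloxy and C4 hydroxyl groups lie on the β face and only H-2α faces the incoming boron-bearing terminus; the inward Me-15 raises the barrier but offers no competing concerted path.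

Step 11
Reactants: 15 2β-[(tert-butyldimethylsilyl)oxy]-10α-(4,4,5,5-tetramethyl-1,3,2-dioxaborolan-2-yl)dauca-5,8-dien-4β-ol
Product: 16 2β-[(tert-butyldimethylsilyl)oxy]dauca-5,8-diene-4β,10α-diol
Conditions: 30% H2O2, 2 M NaOH, THF, 0 °C to rt
Reagents that add atoms: hydrogen peroxide (OO)
Why: Oxidation of the secondary allylic boronate by 1,2-migration from boron to oxygen proceeds with retention and without allylic transposition, giving the 10α-alcohol.

Step 12
Reactants: 16 2β-[(tert-butyldimethylsilyl)oxy]dauca-5,8-diene-4β,10α-diol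
Product: 17 2β-[(tert-butyldimethylsilyl)oxy]-8α,9α-epoxydauc-5-ene-4β,10α-diol
Conditions: VO(acac)2 (5 mol %), t-BuOOH (1.1 equiv, decane), CH2Cl2, 0 °C
Reagents that add atoms: tert-butyl hydroperoxide (CC(C)(C)OO)
Why: In this vanadium-catalysed hydroxyl-directed epoxidation the pseudoaxial secondary allylic 10α-OH delivers oxygen syn to C8=C9, which should be faster than engagement of the C5=C6 bond (buttressed between two quaternary carbons) by the tertiary C4–OH.

Step 13
Reactants: 17 2β-[(tert-butyldimethylsilyl)oxy]-8α,9α-epoxydauc-5-ene-4β,10α-diol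
Product: 20 2β-[(tert-butyldimethylsilyl)oxy]-8α,9α-epoxy-trans-daucane-4β,6α,10α-triol, via 10-O-diisopropylsilyl ether 18 (not isolated), via cyclic siloxane 19 (not isolated)
Conditions: i-Pr2SiHCl, imidazole, DMAP (cat.), CH2Cl2, rt; then Karstedt catalyst (2 mol % Pt), toluene, 60 °C; then KF, KHCO3, 30% H2O2, THF/MeOH, 40 °C
Reagents that add atoms: hydrogen peroxide (OO)
Why: Tamao intramolecular hydrosilylation–oxidation, in which the bulky chlorosilane silylates only the secondary 10α-OH, the platinum-catalysed syn addition of Si–H from this α-face tether puts Si on C6 and H on C5 (six-membered oxasilinane, since Si cannot add to the fully substituted C5), and Tamao–Fleming oxidation replaces Si by OH with retention, should give the trans ring fusion (H-5α) and the 6α-alcohol.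

Step 14
Reactants: 20 2β-[(tert-butyldimethylsilyl)oxy]-8α,9α-epoxy-trans-daucane-4β,6α,10α-triol; 21 angelic acid
Product: 23 6α-angeloyloxy-2β-[(tert-butyldimethylsilyl)oxy]-8α,9α-epoxy-trans-daucane-4β,10α-diol, via mixed anhydride 22 (not isolated)
Conditions: 21, 2,4,6-trichlorobenzoyl chloride, Et3N, toluene, rt; then 20, DMAP, toluene, 50 °C
Reagents that add atoms: none
Why: Yamaguchi esterification with the preformed mixed anhydride, mild enough to keep the Z geometry, should acylate the equatorial 6α-OH (hydrogen-bonded to the C4 hydroxyl) in preference to the axial, neopentylic, epoxide-flanked 10α-OH and the tertiary C4–OH.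

Step 15
Reactants: 23 6α-angeloyloxy-2β-[(tert-butyldimethylsilyl)oxy]-8α,9α-epoxy-trans-daucane-4β,10α-diol
Product: 24 10α-acetoxy-6α-angeloyloxy-2β-[(tert-butyldimethylsilyl)oxy]-8α,9α-epoxy-trans-daucan-4β-ol
Conditions: Ac2O, Et3N, DMAP, CH2Cl2, rt to 40 °C
Reagents that add atoms: acetic anhydride (CC(=O)OC(C)=O)
Why: DMAP-catalysed acetylation of the remaining secondary (10α) alcohol leaves the tertiary C4 alcohol free.

Step 16
Reactants: 24 10α-acetoxy-6α-angeloyloxy-2β-[(tert-butyldimethylsilyl)oxy]-8α,9α-epoxy-trans-daucan-4β-ol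
Product: 25 10α-acetoxy-6α-angeloyloxy-8α,9α-epoxy-trans-daucane-2β,4β-diol
Conditions: TBAF, AcOH (1:1), THF, rt to 40 °C
Reagents that add atoms: none
Why: Fluoride-mediated desilylation, buffered with acetic acid so that the esters and the epoxide survive, frees the 2β-alcohol whose configuration was needed only up to the ring closure.

Step 17
Reactants: 25 10α-acetoxy-6α-angeloyloxy-8α,9α-epoxy-trans-daucane-2β,4β-diol
Product: 26 10α-acetoxy-6α-angeloyloxy-8α,9α-epoxy-4β-hydroxy-trans-daucan-2-one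
Conditions: Dess–Martin periodinane, NaHCO3, CH2Cl2, rt
Reagents that add atoms: none
Why: Dess–Martin oxidation of the only secondary alcohol gives the C2 ketone under buffered, non-basic conditions that avoid retro-aldol cleavage or dehydration of the β-hydroxy ketone.

Step 18
Reactants: 26 10α-acetoxy-6α-angeloyloxy-8α,9α-epoxy-4β-hydroxy-trans-daucan-2-one
Product: 27 10α-acetoxy-6α-angeloyloxy-8α,9α-epoxy-trans-daucane-2α,4β-diol
Conditions: Me4NBH(OAc)3, MeCN/AcOH, −30 to −10 °C
Reagents that add atoms: none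
Why: In this Evans–Saksena reduction the C4β hydroxyl exchanges onto triacetoxyborohydride and delivers hydride intramolecularly to the β face of the C2 ketone, giving the 1,3-anti (2α,4β) diol, while the free reagent does not reduce ketones that lack a neighbouring hydroxyl.

Step 19
Reactants: 27 10α-acetoxy-6α-angeloyloxy-8α,9α-epoxy-trans-daucane-2α,4β-diol
Product: 28 2α,10α-diacetoxy-6α-angeloyloxy-8α,9α-epoxy-trans-daucan-4β-ol (CNP0170993.1)
Conditions: Ac2O, pyridine, DMAP, rt
Reagents that add atoms: acetic anhydride (CC(=O)OC(C)=O)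
Why: DMAP-catalysed acetylation of the secondary 2α-alcohol, to which the hindered tertiary C4–OH is inert, completes the target.

**Compound list**
1 | prop-2-yn-1-ol | C#CCO | starting material
2 | bromomagnesium (2Z)-3-(bromomagnesio)-2-methylprop-2-en-1-olate (formed in situ) | Br[Mg]/C=C(/C)CO[Mg]Br | intermediate
3 | (2Z)-3-iodo-2-methylprop-2-en-1-ol | OC/C(C)=C\I | intermediate
4 | [(1R,2R)-2-iodo-1-methylcyclopropyl]methanol (I and CH2OH cis) | I[C@@H]1C[C@]1(C)CO | intermediate
5 | (4R)-4-[(tert-butyldimethylsilyl)oxy]cyclopent-2-en-1-one | C1=CC(=O)C[C@H]1O[Si](C)(C)C(C)(C)C | starting material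
6 | tert-butyldimethyl{[(1R,2R)-2-methyl-4-[(trimethylsilyl)oxy]cyclopent-3-en-1-yl]oxy}silane (Me and OTBS trans) | C[C@@H]1C=C(O[Si](C)(C)C)C[C@H]1O[Si](C)(C)C(C)(C)C | intermediate
7 | (4R)-4-[(tert-butyldimethylsilyl)oxy]-3-methylcyclopent-2-en-1-one | CC1=CC(=O)C[C@H]1O[Si](C)(C)C(C)(C)C | intermediate
8 | (4R)-4-[(tert-butyldimethylsilyl)oxy]-2-iodo-3-methylcyclopent-2-en-1-one | CC1=C(I)C(=O)C[C@H]1O[Si](C)(C)C(C)(C)C | intermediate
9 | dilithio derivative of 4: lithium (cis-2-lithio-1-methylcyclopropyl)methanolate, Li in place of I with retention (formed in situ) | [Li][C@@H]1C[C@]1(C)CO[Li] | intermediate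
10 | chlorozinc analogue of 9, ZnCl in place of Li on the ring carbon (formed in situ) | Cl[Zn][C@@H]1C[C@]1(C)CO[Li] | intermediate
11 | (4R)-4-[(tert-butyldimethylsilyl)oxy]-2-[(1R,2S)-2-(hydroxymethyl)-2-methylcyclopropyl]-3-methylcyclopent-2-en-1-one | CC1=C([C@@H]2C[C@]2(C)CO)C(=O)C[C@H]1O[Si](C)(C)C(C)(C)C | intermediate
12 | (1S,2R)-2-[(3R)-3-[(tert-butyldimethylsilyl)oxy]-2-methyl-5-oxocyclopent-1-en-1-yl]-1-methylcyclopropane-1-carbaldehyde | CC1=C([C@@H]2C[C@]2(C)C=O)C(=O)C[C@H]1O[Si](C)(C)C(C)(C)C | intermediate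
13 | (4R)-4-[(tert-butyldimethylsilyl)oxy]-3-methyl-2-{(1R,2R)-2-methyl-2-[(E)-2-(4,4,5,5-tetramethyl-1,3,2-dioxaborolan-2-yl)ethenyl]cyclopropyl}cyclopent-2-en-1-one | CC1=C([C@@H]2C[C@]2(C)/C=C/B3OC(C)(C)C(C)(C)O3)C(=O)C[C@H]1O[Si](C)(C)C(C)(C)C | intermediate
14 | (1R,4R)-4-[(tert-butyldimethylsilyl)oxy]-3-methyl-2-{(1R,2R)-2-methyl-2-[(E)-2-(4,4,5,5-tetramethyl-1,3,2-dioxaborolan-2-yl)ethenyl]cyclopropyl}-1-(propan-2-yl)cyclopent-2-en-1-ol (OH and OTBS cis) | CC1=C([C@@H]2C[C@]2(C)/C=C/B3OC(C)(C)C(C)(C)O3)[C@](O)(C(C)C)C[C@H]1O[Si](C)(C)C(C)(C)C | intermediate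
15 | 2β-[(tert-butyldimethylsilyl)oxy]-10α-(4,4,5,5-tetramethyl-1,3,2-dioxaborolan-2-yl)dauca-5,8-dien-4β-ol | C1C(C)=C[C@@H](B3OC(C)(C)C(C)(C)O3)[C@@]2(C)[C@H](O[Si](C)(C)C(C)(C)C)C[C@@](O)(C(C)C)C2=C1 | intermediate
16 | 2β-[(tert-butyldimethylsilyl)oxy]dauca-5,8-diene-4β,10α-diol | C1C(C)=C[C@@H](O)[C@@]2(C)[C@H](O[Si](C)(C)C(C)(C)C)C[C@@](O)(C(C)C)C2=C1 | intermediate
17 | 2β-[(tert-butyldimethylsilyl)oxy]-8α,9α-epoxydauc-5-ene-4β,10α-diol | C1[C@@]3(C)O[C@H]3[C@@H](O)[C@@]2(C)[C@H](O[Si](C)(C)C(C)(C)C)C[C@@](O)(C(C)C)C2=C1 | intermediate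
18 | 10-O-(diisopropylsilyl) ether of 17 (formed in situ) | C1[C@@]3(C)O[C@H]3[C@@H](O[SiH](C(C)C)C(C)C)[C@@]2(C)[C@H](O[Si](C)(C)C(C)(C)C)C[C@@](O)(C(C)C)C2=C1 | intermediate
19 | cyclic siloxane: diisopropylsilylene bridging O-10 and C6 (both α), H-5α, 2β-OTBS, 8α,9α-epoxide, 4β-OH (formed in situ) | CC(C)[Si]4(C(C)C)[C@H]1C[C@@]2(C)O[C@H]2[C@@H](O4)[C@@]2(C)[C@H](O[Si](C)(C)C(C)(C)C)C[C@@](O)(C(C)C)[C@H]12 | intermediate
20 | 2β-[(tert-butyldimethylsilyl)oxy]-8α,9α-epoxy-trans-daucane-4β,6α,10α-triol | O[C@H]1C[C@@]2(C)O[C@H]2[C@@H](O)[C@@]2(C)[C@H](O[Si](C)(C)C(C)(C)C)C[C@@](O)(C(C)C)[C@H]12 | intermediate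
21 | angelic acid, (2Z)-2-methylbut-2-enoic acid | C/C=C(/C)C(=O)O | starting material
22 | angelic 2,4,6-trichlorobenzoic anhydride (formed in situ) | C/C=C(/C)C(=O)OC(=O)c1c(Cl)cc(Cl)cc1Cl | intermediate
23 | 6α-angeloyloxy-2β-[(tert-butyldimethylsilyl)oxy]-8α,9α-epoxy-trans-daucane-4β,10α-diol | C/C=C(/C)C(=O)O[C@H]1C[C@@]2(C)O[C@H]2[C@@H](O)[C@@]2(C)[C@H](O[Si](C)(C)C(C)(C)C)C[C@@](O)(C(C)C)[C@H]12 | intermediate
24 | 10α-acetoxy-6α-angeloyloxy-2β-[(tert-butyldimethylsilyl)oxy]-8α,9α-epoxy-trans-daucan-4β-ol | C/C=C(/C)C(=O)O[C@H]1C[C@@]2(C)O[C@H]2[C@@H](OC(C)=O)[C@@]2(C)[C@H](O[Si](C)(C)C(C)(C)C)C[C@@](O)(C(C)C)[C@H]12 | intermediate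
25 | 10α-acetoxy-6α-angeloyloxy-8α,9α-epoxy-trans-daucane-2β,4β-diol | C/C=C(/C)C(=O)O[C@H]1C[C@@]2(C)O[C@H]2[C@@H](OC(C)=O)[C@@]2(C)[C@H](O)C[C@@](O)(C(C)C)[C@H]12 | intermediate
26 | 10α-acetoxy-6α-angeloyloxy-8α,9α-epoxy-4β-hydroxy-trans-daucan-2-one | C/C=C(/C)C(=O)O[C@H]1C[C@@]2(C)O[C@H]2[C@@H](OC(C)=O)[C@@]2(C)C(=O)C[C@@](O)(C(C)C)[C@H]12 | intermediate
27 | 10α-acetoxy-6α-angeloyloxy-8α,9α-epoxy-trans-daucane-2α,4β-diol | C/C=C(/C)C(=O)O[C@H]1C[C@@]2(C)O[C@H]2[C@@H](OC(C)=O)[C@@]2(C)[C@@H](O)C[C@@](O)(C(C)C)[C@H]12 | intermediate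
28 | 2α,10α-diacetoxy-6α-angeloyloxy-8α,9α-epoxy-trans-daucan-4β-ol (CNP0170993.1) | C/C=C(/C)C(=O)O[C@H]1C[C@@]2(C)O[C@H]2[C@@H](OC(C)=O)[C@@]2(C)[C@@H](OC(C)=O)C[C@@](O)(C(C)C)[C@H]12 | target

**Totals and risks**
Total step count: 19. Longest linear sequence: 17 steps (from 5 through steps 3–19); the other branch (from 1) is 16 steps.

Most likely to fail:

1. Step 10. The rearrangement has to pass a boat transition state with Me-15 pointing inward, so it may be slow at temperatures the boron group tolerates; 1,3-boron shift or protodeboronation of the allylic boronate would then compete. Fallback: carry O-10 as an ether instead of boron. From 14, copper(II)-promoted coupling of the alkenylboronate with 4-methoxybenzyl alcohol (Cu(OAc)2, Et3N, PMBOH, rt) would give the (E)-4-methoxybenzyl enol ether F1. Its thermolysis can be forced (up to 200 °C) to the 10α-PMB ether of the dauca-5,8-diene, F2, by the same [3,3] shift. DDQ (CH2Cl2, pH 7 buffer) then removes the PMB group and the route is rejoined at 16.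

2. Step 13. The platinum hydride may fail to insert into the encumbered C5=C6 bond, or silylation may not distinguish O-10 from the C4 hydroxyl, so that no tethered delivery of H-5/O-6 takes place. Fallback: thermodynamic control of C5 and hydroxyl-directed reduction at C6. From 17, acetylation (Ac2O, DMAP) would give the 10-acetate F3. Hydroboration–oxidation (BH3·THF, then NaBO3) would give a 6-alcohol without regard to configuration; the β-face adduct F4 is expected. Dess–Martin oxidation would give the cis-fused 6-ketone F5. DBU would equilibrate C5 to the trans-fused ketone F6, favoured because the isopropyl group is then trans to C6 and the C4–OH can hydrogen-bond to the C6 carbonyl. Me4NBH(OAc)3, directed by the C4β-OH, would then give the 6α-alcohol F7. Yamaguchi angeloylation of F7 rejoins the route at 24.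

3. Step 9. The organometallic may attack boron (ate-complex formation) or only enolise or reduce the hindered ketone, so that the isopropyl carbinol is not formed. Fallback: introduce the isopropyl group before boron. From 11, i-PrMgCl/CeCl3 (excess, −78 °C) would give the diol F8. Selective oxidation of the primary alcohol (TEMPO, PhI(OAc)2) would give the hydroxy aldehyde F9, which may rest as its lactol. Takai–Utimoto olefination of F9 rejoins the route at 14.

Further compounds
F1 | step 10 | (E)-2-[(4-methoxybenzyl)oxy]ethenyl analogue of 14 (enol ether in place of the boronate) | CC1=C([C@@H]2C[C@]2(C)/C=C/OCc3ccc(OC)cc3)[C@](O)(C(C)C)C[C@H]1O[Si](C)(C)C(C)(C)C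
F2 | step 10 | 2β-[(tert-butyldimethylsilyl)oxy]-10α-[(4-methoxybenzyl)oxy]dauca-5,8-dien-4β-ol | C1C(C)=C[C@@H](OCc3ccc(OC)cc3)[C@@]2(C)[C@H](O[Si](C)(C)C(C)(C)C)C[C@@](O)(C(C)C)C2=C1
F3 | step 13 | 10α-acetoxy-2β-[(tert-butyldimethylsilyl)oxy]-8α,9α-epoxydauc-5-en-4β-ol | C1[C@@]3(C)O[C@H]3[C@@H](OC(C)=O)[C@@]2(C)[C@H](O[Si](C)(C)C(C)(C)C)C[C@@](O)(C(C)C)C2=C1
F4 | step 13 | 10α-acetoxy-2β-[(tert-butyldimethylsilyl)oxy]-8α,9α-epoxy-cis-daucane-4β,6β-diol (5β-H) | O[C@@H]1C[C@@]2(C)O[C@H]2[C@@H](OC(C)=O)[C@@]2(C)[C@H](O[Si](C)(C)C(C)(C)C)C[C@@](O)(C(C)C)[C@@H]12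
F5 | step 13 | 10α-acetoxy-2β-[(tert-butyldimethylsilyl)oxy]-8α,9α-epoxy-4β-hydroxy-cis-daucan-6-one (5β-H) | O=C1C[C@@]2(C)O[C@H]2[C@@H](OC(C)=O)[C@@]2(C)[C@H](O[Si](C)(C)C(C)(C)C)C[C@@](O)(C(C)C)[C@@H]12
F6 | step 13 | 10α-acetoxy-2β-[(tert-butyldimethylsilyl)oxy]-8α,9α-epoxy-4β-hydroxy-trans-daucan-6-one (5α-H) | O=C1C[C@@]2(C)O[C@H]2[C@@H](OC(C)=O)[C@@]2(C)[C@H](O[Si](C)(C)C(C)(C)C)C[C@@](O)(C(C)C)[C@H]12
F7 | step 13 | 10α-acetoxy-2β-[(tert-butyldimethylsilyl)oxy]-8α,9α-epoxy-trans-daucane-4β,6α-diol | O[C@H]1C[C@@]2(C)O[C@H]2[C@@H](OC(C)=O)[C@@]2(C)[C@H](O[Si](C)(C)C(C)(C)C)C[C@@](O)(C(C)C)[C@H]12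
F8 | step 9 | (1R,4R)-4-[(tert-butyldimethylsilyl)oxy]-2-[(1R,2S)-2-(hydroxymethyl)-2-methylcyclopropyl]-3-methyl-1-(propan-2-yl)cyclopent-2-en-1-ol | CC1=C([C@@H]2C[C@]2(C)CO)[C@](O)(C(C)C)C[C@H]1O[Si](C)(C)C(C)(C)C
F9 | step 9 | (1S,2S)-2-[(3R,5R)-3-[(tert-butyldimethylsilyl)oxy]-5-hydroxy-2-methyl-5-(propan-2-yl)cyclopent-1-en-1-yl]-1-methylcyclopropane-1-carbaldehyde | CC1=C([C@@H]2C[C@]2(C)C=O)[C@](O)(C(C)C)C[C@H]1O[Si](C)(C)C(C)(C)C
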